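## Structural features

1. The target is a 1,2,3,4-tetrasubstituted cyclobutane of the head-to-tail (truxillate) type. C1 carries a free CO2H, C2 a 4-hydroxyphenyl group, C3 a carboxyl esterified with the secondary hydroxyl of (R)-3-(3,4-dihydroxyphenyl)lactic acid, and C4 a 3,4-dihydroxyphenyl group.
2. The four ring stereocentres are contiguous, (1R,2R,3S,4S), and every vicinal pair is trans, so the two aryl groups are cis to each other on one face and the two carboxyl groups cis to each other on the other.
3. The ring is chiral only because the two aryl groups differ and the two carboxyl groups differ, so absolute control means placing each aryl group next to the correct carboxyl group; the fifth stereocentre, the (R)-lactate carbon, is remote from the ring.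
4. Formally the molecule is a crossed dimer of rosmarinic acid (C3, C4 and the whole ester side chain) and 4-coumaric acid (C1, C2).
5. Fragile groups are the two catechols (oxidation), the lactate C–H (flanked by acyloxy and carboxyl, base-labile once the carboxyl is an ester), the ring C–H bonds next to carbonyl, and the strained ring.
6. The real difficulty is the strained ring with four contiguous stereocentres in an unsymmetrical head-to-tail array, whose cis aryl–aryl relationship cannot be corrected by enolisation, together with the absolute sense of the ring.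
7. The key step exploits the C1–C2 bond. It joins a carboxyl-bearing carbon to an aryl-bearing carbon, both radical-stabilising, so a nitrogen atom inserted between C1 and C2 turns the ring into a 3,5-diarylpyrrolidine-2,4-dicarboxylate. In that ring the remaining C3–C4 bond is the Cα–Cβ bond of the caffeoyl unit of rosmarinic acid.

## Logic of the disconnections

(Pyrrolidine C2, C3, C4, C5 become cyclobutane C1, C4, C3, C2.)

**13 from 12.** Bonds cut: seven O–CH2Ph bonds (five aryl ethers, two esters). Reason: one neutral hydrogenolysis frees five phenols and two acids at the very end, so no base ever meets the finished lactate ester. Gain: all polar groups are masked by one group type throughout. Demand: the cyclobutane, the non-benzylic lactate C–O bond and five stereocentres must survive H2 over palladium.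

**12 from 9 (through 10 and 11).** Bond cut: ring bond C1–C2 of 12; both carbons are reattached to one nitrogen atom. Reason: the strained ring becomes an unstrained five-membered ring that is the direct product of a convergent cycloaddition, and whose stereocentres can be set by catalysis and equilibration. Gain: ring strain and the whole ring-assembly problem are removed. Demand: nitrogen must be excised with C–C coupling faster than bond rotation or fragmentation, so 9 must already be all-trans, including 2,5-trans.

**9 from 7.** No skeletal bond is cut; only the C5–H bond is exchanged between faces. Reason: a metal-bound azomethine ylide always delivers a 2,5-cis pyrrolidine, so one centre next to nitrogen must be inverted. Gain: the most reliable (endo) cycloaddition mode can be used, and because C2 and C5 both equilibrate, only the C3/C4 configuration has to be set correctly earlier. Demand: epimerisation must be confined to carbons next to nitrogen, must favour the all-trans isomer, and must leave C3, C4 and the lactate centre alone.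

**7 from 5 and 2 (through 6).** Bonds cut: C2–C3 and C4–C5 of the pyrrolidine. Reason: this divides the skeleton into a glycine imine and intact protected rosmarinic acid, which brings C3, C4, the ester link and the (R)-lactate centre ready-made. Gain: two bonds and four stereocentres in one step from two simple partners. Demand: regiocontrol (glycine carbon to Cβ), endo selectivity, and attack on one face of the alkene of 2 under catalyst control.

**5 from 3 and 4; 2 from 1.** Bonds cut: the C=N bond of 5, and five O–benzyl bonds of 2. Reason and gain: all three starting materials are commercial. Demand: benzylation of 1 must not epimerise the lactate centre or isomerise the alkene.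

## Other disconnections considered

Alternative 1: Cut C1–C4 and C2–C3, the two bonds between the cinnamate halves (the first idea that comes to mind). The forward key step is a crossed head-to-tail [2+2] photocycloaddition of 2 with benzyl (E)-3-[4-(benzyloxy)phenyl]prop-2-enoate A1. In the stacked head-to-tail arrangement that crystals, templates or excimers favour, each aryl group lies over the carboxyl of the partner, so the expected cycloadduct is the α-type dimer A2 with the aryl groups trans. The carbons that would need inversion carry aryl groups and cannot be epimerised through an enolate. Homodimers, head-to-head adducts and E/Z isomerisation would also compete, and nothing controls the absolute sense of the ring. The route is short, but it does not address the stereochemical problem that the chosen plan solves.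

Alternative 2: Cut the two ring-to-aryl bonds at C2 and C4. The forward key step is a pair of directed, Pd(OAc)2-catalysed C(sp3)–H arylations of the cis-cyclobutane-1,3-dicarboxylic acid derivative A3 with the two aryl iodides in turn, giving the all-cis diaryl amide A4. The aryl groups enter cis to the directing group, so the cis aryl–aryl relationship is natural. However, the absolute configuration is decided in the first arylation, between two enantiotopic CH2 groups of an achiral substrate, and that arylation must also stop cleanly at one aryl group. A4 then needs two base epimerisations, cleavage of a hindered auxiliary amide, and late esterification of a hindered acid with the lactate alcohol. This means nine or more linear steps, with the lactate either exposed to base or attached last.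

Alternative 3: Cut C1–C2 in a different sense, as a Wolff ring contraction. The forward key step is photolysis of the 2-diazocyclopentanone A5 in aqueous solvent: the aryl-bearing carbon migrates with retention and the ketene is hydrated to the C1 acid. The trisubstituted cyclopentanone behind A5 has no one-step convergent asymmetric assembly comparable to a cycloaddition. Hydration of the ketene should protonate C1 from the face away from the two flanking aryl groups, putting the carboxyl cis to both. The base correction that follows conflicts with the lactate ester, or forces it to be attached last. The plan is longer and its last stereocentre is set the wrong way.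

Key step: step 5

Assumption: (R)-rosmarinic acid, glycine benzyl ester hydrochloride and 4-(benzyloxy)benzaldehyde are taken as commercial. In step 3 the requirement is addition to the Cα-Si/Cβ-Si face of the alkene of 2, with the face chosen by the ligand enantiomer.

## Steps

Step 1
Reactants: 1 (R)-rosmarinic acid
Product: 2 benzyl (2R)-3-[3,4-bis(benzyloxy)phenyl]-2-({(2E)-3-[3,4-bis(benzyloxy)phenyl]prop-2-enoyl}oxy)propanoate
Conditions: BnBr (6 equiv), K2CO3 (6 equiv), DMF, N2, rt
Reagents that add atoms: benzyl bromide, BrCc1ccccc1
Why: Williamson etherification of the four phenols and O-alkylation of the carboxylate; carbonate at room temperature is far too weak to enolise the α-acyloxy ester or to isomerise the (E)-alkene, so the (R) centre is carried through and no new stereocentre forms.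

Step 2
Reactants: 3 glycine benzyl ester hydrochloride; 4 4-(benzyloxy)benzaldehyde
Product: 5 benzyl N-[(E)-4-(benzyloxy)benzylidene]glycinate
Conditions: Et3N (1.05 equiv), MgSO4, CH2Cl2, rt; filtered and used crude
Reagents that add atoms: none
Why: Imine condensation of the liberated primary amine with a non-enolisable aryl aldehyde, driven by removal of water; the (E)-aldimine forms and there is no stereocentre.

Step 3
Reactants: 5 benzyl N-[(E)-4-(benzyloxy)benzylidene]glycinate; 2 penta-O-benzyl rosmarinate
Product: 7 benzyl (2R,3S,4R,5S)-3-[3,4-bis(benzyloxy)phenyl]-5-[4-(benzyloxy)phenyl]-4-({(2R)-1-(benzyloxy)-3-[3,4-bis(benzyloxy)phenyl]-1-oxopropan-2-yl}oxycarbonyl)pyrrolidine-2-carboxylate (endo adduct; 2,4,5-cis; 3-trans), via silver azomethine ylide 6 (not isolated)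
Conditions: AgOAc (5 mol %), QUINAP (5.5 mol %, enantiomer chosen for the 3S,4R adduct), iPr2NEt (10 mol %), THF, −20 °C to rt
Reagents that add atoms: none
Why: Catalytic asymmetric 1,3-dipolar cycloaddition of a metal-bound azomethine ylide: N,O-chelation to monovalent silver acidifies the glycine CH2 and the amine base gives the W-shaped ylide 6, which fixes 2,5-cis; the (E)-alkene geometry is transferred as 3,4-trans, the ester carbonyl lies endo under the metal (4,5-cis), and the P,N-ligand leaves open the Cα-Si/Cβ-Si face of the alkene (3S,4R); the regiochemistry follows from the nucleophilic ylide carbon attacking the β-carbon of the cinnamate.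

Step 4
Reactants: 7 endo pyrrolidine (2R,3S,4R,5S)
Product: 9 benzyl (2R,3S,4R,5R)-3-[3,4-bis(benzyloxy)phenyl]-5-[4-(benzyloxy)phenyl]-4-({(2R)-1-(benzyloxy)-3-[3,4-bis(benzyloxy)phenyl]-1-oxopropan-2-yl}oxycarbonyl)pyrrolidine-2-carboxylate (all-trans), via C5 aminoalkyl radical 8 (not isolated)
Conditions: [Ir{dF(CF3)ppy}2(dtbbpy)]PF6 (1 mol %), PhSH (1 equiv), MeCN/MeOH, blue LEDs, rt, degassed
Reagents that add atoms: none
Why: Photoredox/thiol epimerisation of an α-amino stereocentre by reversible hydrogen-atom transfer: the thiyl radical abstracts the weak, hydridic, benzylic C5–H, and planar radical 8 takes hydrogen back from PhSH on either face until the thermodynamically preferred all-trans isomer, freed of the 4,5-cis aryl/ester contact, dominates; C3, C4 and the electron-poor lactate C–H are not α to nitrogen and stay fixed, so the C3/C4 configuration from step 3 anchors the result, and C2, also α to nitrogen, already sits trans to the C3 aryl group.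

Step 5
Reactants: 9 all-trans pyrrolidine (2R,3S,4R,5R)
Product: 12 benzyl (1R,2R,3S,4S)-4-[3,4-bis(benzyloxy)phenyl]-2-[4-(benzyloxy)phenyl]-3-({(2R)-1-(benzyloxy)-3-[3,4-bis(benzyloxy)phenyl]-1-oxopropan-2-yl}oxycarbonyl)cyclobutane-1-carboxylate, via 1,1-diazene 10 (not isolated), via singlet 1,4-biradical 11 (not isolated)
Conditions: PhI(OH)OTs (2.5 equiv), H2NCO2NH4 (8 equiv), CF3CH2OH, 80 °C
Reagents that add atoms: none
Why: PhI(OH)OTs and ammonia released from ammonium carbamate give an electrophilic iodonitrene that transfers NH to the ring nitrogen, and a second equivalent of the trivalent iodine oxidant takes the resulting hydrazine to 1,1-diazene 10. Diazene 10 loses N2 to give singlet 1,4-biradical 11, whose termini (the former C2, stabilised by the ester, and the former C5, benzylic) couple to form the C1–C2 bond of the cyclobutane. The closest known reaction type is the iodonitrene-mediated nitrogen deletion of polysubstituted pyrrolidines to cyclobutanes, the modern form of the oxidation of N-aminopyrrolidines. The four-membered ring is closed by radical–radical recombination within the singlet 1,4-diyl, a five-to-four ring contraction, and not by a polar closure. C3 and C4 of 12 are spectators that keep the configuration set in step 3; C1 and C2 are re-formed with retention because coupling in the singlet diyl is faster than rotation about the bonds to the radical centres. The retained all-trans arrangement is also the least strained one, so retention and thermodynamic preference point the same way. The step needs coupling to win over β-scission of the central C–C bond into two cinnamate esters, and N-amination to win over oxidation of the benzyloxyarenes. The first is served by the ring-derived gauche geometry and short lifetime of the singlet diyl, the second by the much higher nucleophilicity of the secondary amine in the ammonia-buffered medium.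

Step 6
Reactants: 12 hepta-benzyl cyclobutane (1R,2R,3S,4S)
Product: 13 (1R,2R,3S,4S)-3-{[(1R)-1-carboxy-2-(3,4-dihydroxyphenyl)ethoxy]carbonyl}-4-(3,4-dihydroxyphenyl)-2-(4-hydroxyphenyl)cyclobutane-1-carboxylic acid
Conditions: H2 (1 atm), 10% Pd/C, THF/MeOH, rt; work-up under argon
Reagents that add atoms: none
Why: Heterogeneous hydrogenolysis cleaves the five benzyl aryl ethers and two benzyl esters under neutral conditions; the cyclobutane C–C bonds, the non-benzylic lactate C–O bond and all five stereocentres are inert, and no new stereocentre forms.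

## Compound list

1 | (R)-rosmarinic acid | O=C(/C=C/c1ccc(O)c(O)c1)O[C@H](Cc1ccc(O)c(O)c1)C(=O)O | starting material
2 | benzyl (2R)-3-[3,4-bis(benzyloxy)phenyl]-2-({(2E)-3-[3,4-bis(benzyloxy)phenyl]prop-2-enoyl}oxy)propanoate (penta-O-benzyl rosmarinate) | O=C(/C=C/c1ccc(OCc2ccccc2)c(OCc2ccccc2)c1)O[C@H](Cc1ccc(OCc2ccccc2)c(OCc2ccccc2)c1)C(=O)OCc1ccccc1 | intermediate
3 | glycine benzyl ester hydrochloride | Cl.NCC(=O)OCc1ccccc1 | starting material
4 | 4-(benzyloxy)benzaldehyde | O=Cc1ccc(OCc2ccccc2)cc1 | starting material
5 | benzyl N-[(E)-4-(benzyloxy)benzylidene]glycinate | O=C(C/N=C/c1ccc(OCc2ccccc2)cc1)OCc1ccccc1 | intermediate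
6 | silver azomethine ylide of 5 (N,O-chelated silver enolate, W-shaped, ligand omitted) | [Ag+].[O-]/C(OCc1ccccc1)=C\N=C\c1ccc(OCc2ccccc2)cc1 | intermediate
7 | benzyl (2R,3S,4R,5S)-3-[3,4-bis(benzyloxy)phenyl]-5-[4-(benzyloxy)phenyl]-4-({(2R)-1-(benzyloxy)-3-[3,4-bis(benzyloxy)phenyl]-1-oxopropan-2-yl}oxycarbonyl)pyrrolidine-2-carboxylate (endo adduct) | O=C(OCc2ccccc2)[C@@H]1N[C@H](c2ccc(OCc3ccccc3)cc2)[C@H](C(=O)O[C@H](Cc2ccc(OCc3ccccc3)c(OCc3ccccc3)c2)C(=O)OCc2ccccc2)[C@H]1c1ccc(OCc2ccccc2)c(OCc2ccccc2)c1 | intermediate
8 | C5 aminoalkyl radical of 7 (planar at C5; 2R,3S,4R retained) | O=C(OCc2ccccc2)[C@@H]1N[C](c2ccc(OCc3ccccc3)cc2)[C@H](C(=O)O[C@H](Cc2ccc(OCc3ccccc3)c(OCc3ccccc3)c2)C(=O)OCc2ccccc2)[C@H]1c1ccc(OCc2ccccc2)c(OCc2ccccc2)c1 | intermediate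
9 | benzyl (2R,3S,4R,5R)-3-[3,4-bis(benzyloxy)phenyl]-5-[4-(benzyloxy)phenyl]-4-({(2R)-1-(benzyloxy)-3-[3,4-bis(benzyloxy)phenyl]-1-oxopropan-2-yl}oxycarbonyl)pyrrolidine-2-carboxylate (all-trans) | O=C(OCc2ccccc2)[C@@H]1N[C@@H](c2ccc(OCc3ccccc3)cc2)[C@H](C(=O)O[C@H](Cc2ccc(OCc3ccccc3)c(OCc3ccccc3)c2)C(=O)OCc2ccccc2)[C@H]1c1ccc(OCc2ccccc2)c(OCc2ccccc2)c1 | intermediate
10 | 1,1-diazene (isodiazene) of 9, ring nitrogen doubly bonded to a terminal nitrogen; configuration of 9 retained | O=C(OCc2ccccc2)[C@@H]1[N+](=[N-])[C@@H](c2ccc(OCc3ccccc3)cc2)[C@H](C(=O)O[C@H](Cc2ccc(OCc3ccccc3)c(OCc3ccccc3)c2)C(=O)OCc2ccccc2)[C@H]1c1ccc(OCc2ccccc2)c(OCc2ccccc2)c1 | intermediate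
11 | singlet 1,4-biradical from 10 (radical centres at the former C2 and C5; former C3 and C4 configured as in 9) | O=C(OCc1ccccc1)[CH][C@H](c1ccc(OCc2ccccc2)c(OCc2ccccc2)c1)[C@@H](C(=O)O[C@H](Cc1ccc(OCc2ccccc2)c(OCc2ccccc2)c1)C(=O)OCc1ccccc1)[CH]c1ccc(OCc2ccccc2)cc1 | intermediate
12 | benzyl (1R,2R,3S,4S)-4-[3,4-bis(benzyloxy)phenyl]-2-[4-(benzyloxy)phenyl]-3-({(2R)-1-(benzyloxy)-3-[3,4-bis(benzyloxy)phenyl]-1-oxopropan-2-yl}oxycarbonyl)cyclobutane-1-carboxylate | O=C(OCc2ccccc2)[C@@H]1[C@@H](c2ccc(OCc3ccccc3)cc2)[C@H](C(=O)O[C@H](Cc2ccc(OCc3ccccc3)c(OCc3ccccc3)c2)C(=O)OCc2ccccc2)[C@H]1c1ccc(OCc2ccccc2)c(OCc2ccccc2)c1 | intermediate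
13 | (1R,2R,3S,4S)-3-{[(1R)-1-carboxy-2-(3,4-dihydroxyphenyl)ethoxy]carbonyl}-4-(3,4-dihydroxyphenyl)-2-(4-hydroxyphenyl)cyclobutane-1-carboxylic acid | O=C(O)[C@@H]1[C@@H](c2ccc(O)cc2)[C@H](C(=O)O[C@H](Cc2ccc(O)c(O)c2)C(=O)O)[C@H]1c1ccc(O)c(O)c1 | target

## Step count and least certain steps

Total step count: 6. Longest linear sequence: 5 steps (steps 1, 3, 4, 5, 6 from 1; the imine branch, steps 2, 3, 4, 5, 6, is equally long).

**Step 5 (key step).** The most likely failure is β-scission of the central C–C bond of 11 into two cinnamate esters instead of coupling, because both fragments are conjugated. Oxidation of the electron-rich benzyloxyarenes by the trivalent iodine reagent and ammonolysis of benzyl esters in hot trifluoroethanol could also erode the step. Fallback, from 9 back to 12: the N–N bond is made by nitrosation and the diazene is generated from an isolated hydrazine at low temperature. Treatment of 9 with tBuONO (THF, rt) gives N-nitrosopyrrolidine F1. Reduction with Zn in AcOH at 0 °C gives N-aminopyrrolidine F2. Oxidation of F2 with HgO (CH2Cl2, 0 °C to rt) generates 10 without iodine reagent, ammonia or heat; loss of N2 and coupling return to 12. The lower temperature should also favour barrierless coupling over scission.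

**Step 3.** The electron-rich β-aryl acrylate of a secondary alcohol may react slowly, so that self-condensation of the ylide with a second molecule of imine, or imine hydrolysis, competes. Endo selectivity may be incomplete, and facial discrimination by the ligand on this bulky ester may be weak. Fallback, from 2 and 5 back to 7: catalyst control is replaced by separation based on the lactate centre. The achiral, more forcing protocol (AgOAc 10 mol %, Et3N, toluene, rt) relies on the inherent endo preference and should give 7 together with its ring-antipodal endo diastereomer F3. The (R)-lactate centre makes these two diastereomers, so they can be separated by chromatography or crystallisation, and 7 goes on to step 4.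

**Step 4.** The equilibration may stop short of the all-trans isomer. Radical 8 may be oxidised further to the cyclic imine, which would tautomerise irreversibly to an enamino ester. Hydrogen abstraction at other benzylic positions may cause slow degradation. Fallback, from 5 back to 9: the wrong centre is moved from C5 to the base-labile C2 and corrected by base before the lactate is attached.
- Knoevenagel–Doebner condensation of commercial 3,4-bis(benzyloxy)benzaldehyde with malonic acid (pyridine, piperidine, 90 °C) gives cinnamic acid F4.
- Coupling with 3,5-dimethylpyrazole (EDC·HCl, DMAP) gives acyl pyrazole F5.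
- Exo-selective cycloaddition of 5 with F5 (Cu(CH3CN)4PF6, DTBM-Segphos, Et3N, THF) gives exo adduct F6, in which the aryl groups are already cis and only C2 is wrong.
- DBU in toluene epimerises C2 to all-trans acyl pyrazole F7.
- Acyl transfer (DMAP, iPr2NEt, toluene, 60 °C) to lactate alcohol F8 gives 9. F8 is made from sodium (R)-3-(3,4-dihydroxyphenyl)lactate with BnBr and K2CO3.

**Step 6.** Hydrogenolysis of seven benzyl groups may stall through catalyst poisoning by traces of sulfur or iodine carried over from steps 4 and 5. A benzylic bond of the strained ring may be opened, and the catechols may oxidise in air during isolation. Fallback, from 12 back to 13: non-reductive Lewis-acid debenzylation with BCl3 and pentamethylbenzene as cation scavenger (CH2Cl2, −78 °C), followed by a methanol quench under argon. This cleaves benzyl ethers and benzyl esters without hydrogen or metal and makes no new intermediate.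

## Further compounds

F1 | step 5 | benzyl (2R,3S,4R,5R)-3-[3,4-bis(benzyloxy)phenyl]-5-[4-(benzyloxy)phenyl]-4-({(2R)-1-(benzyloxy)-3-[3,4-bis(benzyloxy)phenyl]-1-oxopropan-2-yl}oxycarbonyl)-1-nitrosopyrrolidine-2-carboxylate | O=C(OCc2ccccc2)[C@@H]1N(N=O)[C@@H](c2ccc(OCc3ccccc3)cc2)[C@H](C(=O)O[C@H](Cc2ccc(OCc3ccccc3)c(OCc3ccccc3)c2)C(=O)OCc2ccccc2)[C@H]1c1ccc(OCc2ccccc2)c(OCc2ccccc2)c1
F2 | step 5 | benzyl (2R,3S,4R,5R)-1-amino-3-[3,4-bis(benzyloxy)phenyl]-5-[4-(benzyloxy)phenyl]-4-({(2R)-1-(benzyloxy)-3-[3,4-bis(benzyloxy)phenyl]-1-oxopropan-2-yl}oxycarbonyl)pyrrolidine-2-carboxylate | O=C(OCc2ccccc2)[C@@H]1N(N)[C@@H](c2ccc(OCc3ccccc3)cc2)[C@H](C(=O)O[C@H](Cc2ccc(OCc3ccccc3)c(OCc3ccccc3)c2)C(=O)OCc2ccccc2)[C@H]1c1ccc(OCc2ccccc2)c(OCc2ccccc2)c1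
F3 | step 3 | benzyl (2S,3R,4S,5R)-3-[3,4-bis(benzyloxy)phenyl]-5-[4-(benzyloxy)phenyl]-4-({(2R)-1-(benzyloxy)-3-[3,4-bis(benzyloxy)phenyl]-1-oxopropan-2-yl}oxycarbonyl)pyrrolidine-2-carboxylate (ring-antipodal endo diastereomer of 7) | O=C(OCc2ccccc2)[C@H]1N[C@@H](c2ccc(OCc3ccccc3)cc2)[C@@H](C(=O)O[C@H](Cc2ccc(OCc3ccccc3)c(OCc3ccccc3)c2)C(=O)OCc2ccccc2)[C@@H]1c1ccc(OCc2ccccc2)c(OCc2ccccc2)c1
F4 | step 4 | (2E)-3-[3,4-bis(benzyloxy)phenyl]prop-2-enoic acid | O=C(O)/C=C/c1ccc(OCc2ccccc2)c(OCc2ccccc2)c1
F5 | step 4 | (2E)-3-[3,4-bis(benzyloxy)phenyl]-1-(3,5-dimethyl-1H-pyrazol-1-yl)prop-2-en-1-one | Cc1cc(C)n(n1)C(=O)/C=C/c1ccc(OCc2ccccc2)c(OCc2ccccc2)c1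
F6 | step 4 | benzyl (2S,3S,4R,5R)-3-[3,4-bis(benzyloxy)phenyl]-5-[4-(benzyloxy)phenyl]-4-(3,5-dimethyl-1H-pyrazole-1-carbonyl)pyrrolidine-2-carboxylate (exo adduct) | O=C(OCc2ccccc2)[C@H]1N[C@@H](c2ccc(OCc3ccccc3)cc2)[C@H](C(=O)n2nc(C)cc2C)[C@H]1c1ccc(OCc2ccccc2)c(OCc2ccccc2)c1
F7 | step 4 | benzyl (2R,3S,4R,5R)-3-[3,4-bis(benzyloxy)phenyl]-5-[4-(benzyloxy)phenyl]-4-(3,5-dimethyl-1H-pyrazole-1-carbonyl)pyrrolidine-2-carboxylate (all-trans) | O=C(OCc2ccccc2)[C@@H]1N[C@@H](c2ccc(OCc3ccccc3)cc2)[C@H](C(=O)n2nc(C)cc2C)[C@H]1c1ccc(OCc2ccccc2)c(OCc2ccccc2)c1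
F8 | step 4 | benzyl (2R)-3-[3,4-bis(benzyloxy)phenyl]-2-hydroxypropanoate | O[C@H](Cc1ccc(OCc2ccccc2)c(OCc2ccccc2)c1)C(=O)OCc1ccccc1
F0 | step 6 | none | none
A1 | alternative 1 | benzyl (2E)-3-[4-(benzyloxy)phenyl]prop-2-enoate | O=C(/C=C/c1ccc(OCc2ccccc2)cc1)OCc1ccccc1
A2 | alternative 1 | benzyl (1R,2R,3R,4R)-4-[3,4-bis(benzyloxy)phenyl]-2-[4-(benzyloxy)phenyl]-3-({(2R)-1-(benzyloxy)-3-[3,4-bis(benzyloxy)phenyl]-1-oxopropan-2-yl}oxycarbonyl)cyclobutane-1-carboxylate (α-type head-to-tail photodimer, aryl groups trans; one of two ring-antipodal diastereomers) | O=C(OCc2ccccc2)[C@@H]1[C@@H](c2ccc(OCc3ccccc3)cc2)[C@@H](C(=O)O[C@H](Cc2ccc(OCc3ccccc3)c(OCc3ccccc3)c2)C(=O)OCc2ccccc2)[C@@H]1c1ccc(OCc2ccccc2)c(OCc2ccccc2)c1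
A3 | alternative 2 | methyl (1s,3s)-3-(quinolin-8-ylcarbamoyl)cyclobutane-1-carboxylate (cis) | COC(=O)[C@H]1C[C@@H](C(=O)Nc2cccc3cccnc23)C1
A4 | alternative 2 | methyl (1R,2R,3S,4S)-4-[3,4-bis(benzyloxy)phenyl]-2-[4-(benzyloxy)phenyl]-3-(quinolin-8-ylcarbamoyl)cyclobutane-1-carboxylate (all-cis) | O=C(Nc2cccc3cccnc23)[C@H]1[C@@H](c2ccc(OCc3ccccc3)cc2)[C@@H](C(=O)OC)[C@H]1c1ccc(OCc2ccccc2)c(OCc2ccccc2)c1
A5 | alternative 3 | methyl (1R,2S,5R)-2-[3,4-bis(benzyloxy)phenyl]-5-[4-(benzyloxy)phenyl]-3-diazo-4-oxocyclopentane-1-carboxylate | [N-]=[N+]=C1C(=O)[C@@H](c2ccc(OCc3ccccc3)cc2)[C@H](C(=O)OC)[C@H]1c1ccc(OCc2ccccc2)c(OCc2ccccc2)c1
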